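## Retrosynthetic overview
1. Target ⇒ one global Pd/C hydrogenolysis (two ArO–Bn, one traceless Ar–Br) of the fully assembled, otherwise unprotected sesquilignan.
2. C7''–C8'' bond (7''S,8''S, threo): L-threonine-type primary-amine syn cross-aldol of the ring-B aryloxyacetaldehyde with 6-bromo-O-benzylvanillin, then NaBH4 to give C9''H2OH.
3. Aryloxyacetaldehyde ⇐ ozonolysis of an O-allyl ether. C3–CH2Ar bond (3R) ⇐ trans-selective alkylation of the hydroxy-lactone dianion with O-benzylvanillyl bromide.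
4. C4–C7 bond (4R,7R): L-proline anti cross-aldol of methyl 4-oxobutanoate with O-allylvanillin, then NaBH4 and lactonisation.
5. Ring order: the γ-butyrolactone is the only ring made and is closed in the first step. The three arenes are bought.

Assumption: locants are lactone O1/C2(=O)/C3/C4/C5, ring-B carbinol C7 and glycerol chain C7''/C8''/C9''; CIP analysis of the SMILES gives (3R,4R,7R,7''S,8''S), that is a trans-lactone and a threo (zigzag-syn) β-O-4 unit; compounds 1, 2, 6 and 12 are taken as catalogue chemicals.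

## Route

Step 1
Reactants: 1 4-(allyloxy)-3-methoxybenzaldehyde (O-allylvanillin); 2 methyl 4-oxobutanoate
Product: 5 (4R)-4-{(R)-[4-(allyloxy)-3-methoxyphenyl](hydroxy)methyl}dihydrofuran-2(3H)-one, via anti-aldol aldehyde 3 (not isolated), via diol ester 4 (not isolated)
Conditions: L-proline (30 mol %), DMF, 4 °C, 2 added over 24 h to 1 (2 equiv), 48 h; then MeOH, NaBH4, −10 to 0 °C; aq NH4Cl
Reagents that add atoms: none
Why: Proline enamine cross-aldol (Houk–List transition state): the E-enamine of 2 adds to the Re face of 1 to give the anti-aldol, setting C4 (R) and C7 (R) together as the first stereocentres, after which NaBH4 reduces the formyl group before it can epimerise and the primary alkoxide closes the γ-lactone on the methyl ester faster than the benzylic one.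

Step 2
Reactants: 6 [4-(benzyloxy)-3-methoxyphenyl]methanol
Product: 7 1-(benzyloxy)-4-(bromomethyl)-2-methoxybenzene
Conditions: PBr3 (0.4 equiv), Et2O, 0 °C, 1 h; used at once
Reagents that add atoms: phosphorus tribromide BrP(Br)Br
Why: PBr3 bromination (SN2 on the phosphite ester) of an activated benzylic alcohol is fast and clean, and no stereocentre is involved.

Step 3
Reactants: 5 hydroxy-lactone; 7 benzylic bromide
Product: 9 (3R,4R)-4-{(R)-[4-(allyloxy)-3-methoxyphenyl](hydroxy)methyl}-3-[4-(benzyloxy)-3-methoxybenzyl]dihydrofuran-2(3H)-one, via dilithio dianion 8 (not isolated)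
Conditions: 5 added to LDA (2.15 equiv, commercial solution), THF, −78 °C, 1 h; 7 (1.2 equiv), −78 to −45 °C; AcOH quench at −78 °C
Reagents that add atoms: none
Why: Alkoxide/enolate dianion alkylation (SN2 lactone-enolate alkylation): the enolised lactone cannot be attacked by the C7 alkoxide, the cold lithium alkoxide is inert to the bromide, and the electrophile approaches anti to the bulky C4 substituent to give the trans-3,4 lactone (3R), which is also the thermodynamic isomer.

Step 4
Reactants: 9 allyl ether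
Product: 11 2-{4-[(R)-{(3R,4R)-4-[4-(benzyloxy)-3-methoxybenzyl]-5-oxotetrahydrofuran-3-yl}(hydroxy)methyl]-2-methoxyphenoxy}acetaldehyde, via secondary ozonide 10 (not isolated)
Conditions: O3, CH2Cl2, −78 °C (Sudan III end point); then Me2S, −78 °C to rt; used crude
Reagents that add atoms: ozone [O-][O+]=O
Why: Criegee ozonolysis with reductive work-up cleaves the only alkene under neutral conditions, which avoids the acid that would ionise the electron-rich C7 carbinol into an aryltetralin, and no stereocentre is touched.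

Step 5
Reactants: 12 4-(benzyloxy)-3-methoxybenzaldehyde (O-benzylvanillin)
Product: 13 4-(benzyloxy)-2-bromo-5-methoxybenzaldehyde
Conditions: Br2 (1.05 equiv), NaOAc, AcOH, rt
Reagents that add atoms: bromine BrBr
Why: Electrophilic aromatic bromination goes para to the methoxy group (ortho to CHO), and the bromine acts as a traceless activator that raises the electrophilicity of the aldehyde for step 6 and leaves in step 7.

Step 6
Reactants: 11 aryloxyacetaldehyde; 13 bromo aldehyde
Product: 15 (3R,4R)-3-[4-(benzyloxy)-3-methoxybenzyl]-4-{(R)-[4-({(1S,2S)-1-[4-(benzyloxy)-2-bromo-5-methoxyphenyl]-1,3-dihydroxypropan-2-yl}oxy)-3-methoxyphenyl](hydroxy)methyl}dihydrofuran-2(3H)-one, via syn-aldol aldehyde 14 (not isolated)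
Conditions: O-tert-butyl-L-threonine (30 mol %), H2O (3 equiv), NMP, 4 °C, 11 added over 24 h to 13 (5 equiv), then 24 h; then MeOH, NaBH4, −20 to 0 °C
Reagents that add atoms: none
Why: Proposed new method: a primary-amino-acid-catalysed, syn-selective enamine cross-aldol with an α-aryloxyacetaldehyde as donor and an aromatic aldehyde as acceptor; condensation of 11 with the NH2 group gives a secondary enamine whose (Z)-isomer is held by an N–H···O hydrogen bond to the guaiacyl ether/methoxy oxygen pair, the catalyst carboxylic acid activates the carbonyl of 13 in a Houk–List-type hydrogen-bonded cyclic transition state, the CH(Ot-Bu)CH3 arm blocks one enamine face, and bond formation on the Re face of 13 gives the syn aldol 14 (2R,3S), which is (8''S,7''S) after reduction, with the remote lactone stereocentres playing no role; slow addition of 11 into excess ortho-bromo-activated 13 holds down self-aldol of the very electrophilic donor, and immediate NaBH4 reduction (lactone inert at or below 0 °C) freezes the labile α-aryloxy aldehyde; the closest known reaction types are the threonine-type primary-amine syn-aldol of hydroxyacetone and protected dihydroxyacetone with aryl aldehydes and the proline anti-aldol of α-alkoxyacetaldehydes.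

Step 7
Reactants: 15 bis-benzyl bromo precursor
Product: 16 target, (3R,4R)-4-{(R)-[4-({(1S,2S)-1,3-dihydroxy-1-(4-hydroxy-3-methoxyphenyl)propan-2-yl}oxy)-3-methoxyphenyl](hydroxy)methyl}-3-(4-hydroxy-3-methoxybenzyl)dihydrofuran-2(3H)-one
Conditions: H2 (1 atm), 10 % Pd/C, NaOAc (1.5 equiv), EtOAc/EtOH 1:1, rt, 2–3 h (stopped at full conversion)
Reagents that add atoms: none
Why: Heterogeneous hydrogenolysis removes both aryl benzyl ethers and the aryl bromide at 1 atm much faster than it cleaves benzylic C–OH bonds, the acetate buffer traps HBr so neither carbinol ionises, and no stereocentre is affected.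

## Compound list
1 | 4-(allyloxy)-3-methoxybenzaldehyde | C=CCOc1ccc(C=O)cc1OC | starting material
2 | methyl 4-oxobutanoate | COC(=O)CCC=O | starting material
3 | methyl (3S,4R)-4-[4-(allyloxy)-3-methoxyphenyl]-3-formyl-4-hydroxybutanoate (anti-aldol) | COC(=O)C[C@H](C=O)[C@@H](O)c1ccc(OCC=C)c(OC)c1 | intermediate
4 | methyl (3R,4R)-4-[4-(allyloxy)-3-methoxyphenyl]-4-hydroxy-3-(hydroxymethyl)butanoate | COC(=O)C[C@H](CO)[C@@H](O)c1ccc(OCC=C)c(OC)c1 | intermediate
5 | (4R)-4-{(R)-[4-(allyloxy)-3-methoxyphenyl](hydroxy)methyl}dihydrofuran-2(3H)-one | O=C1C[C@H](CO1)[C@@H](O)c2ccc(OCC=C)c(OC)c2 | intermediate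
6 | [4-(benzyloxy)-3-methoxyphenyl]methanol | COc1cc(CO)ccc1OCc1ccccc1 | starting material
7 | 1-(benzyloxy)-4-(bromomethyl)-2-methoxybenzene | COc1cc(CBr)ccc1OCc1ccccc1 | intermediate
8 | dilithio dianion of 5 (C7 lithium alkoxide, lactone lithium enolate; 4R,7R) | [Li+].[Li+].[O-]C1=C[C@H](CO1)[C@@H]([O-])c2ccc(OCC=C)c(OC)c2 | intermediate
9 | (3R,4R)-4-{(R)-[4-(allyloxy)-3-methoxyphenyl](hydroxy)methyl}-3-[4-(benzyloxy)-3-methoxybenzyl]dihydrofuran-2(3H)-one | COc1cc(C[C@H]2C(=O)OC[C@@H]2[C@@H](O)c2ccc(OCC=C)c(OC)c2)ccc1OCc1ccccc1 | intermediate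
10 | secondary ozonide of 9 (ArOCH2-substituted 1,2,4-trioxolane, epimers at the ozonide carbon) | COc1cc(C[C@H]2C(=O)OC[C@@H]2[C@@H](O)c2ccc(OCC3OCOO3)c(OC)c2)ccc1OCc1ccccc1 | intermediate
11 | 2-{4-[(R)-{(3R,4R)-4-[4-(benzyloxy)-3-methoxybenzyl]-5-oxotetrahydrofuran-3-yl}(hydroxy)methyl]-2-methoxyphenoxy}acetaldehyde | COc1cc(C[C@H]2C(=O)OC[C@@H]2[C@@H](O)c2ccc(OCC=O)c(OC)c2)ccc1OCc1ccccc1 | intermediate
12 | 4-(benzyloxy)-3-methoxybenzaldehyde | COc1cc(C=O)ccc1OCc1ccccc1 | starting material
13 | 4-(benzyloxy)-2-bromo-5-methoxybenzaldehyde | COc1cc(C=O)c(Br)cc1OCc1ccccc1 | intermediate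
14 | (2R,3S)-3-[4-(benzyloxy)-2-bromo-5-methoxyphenyl]-3-hydroxy-2-(aryloxy)propanal, aryl = ring B of 11 (syn-aldol) | COc1cc(C[C@H]2C(=O)OC[C@@H]2[C@@H](O)c2ccc(O[C@@H](C=O)[C@@H](O)c3cc(OC)c(OCc4ccccc4)cc3Br)c(OC)c2)ccc1OCc1ccccc1 | intermediate
15 | bis-O-benzyl 6''-bromo derivative of the target (3R,4R,7R,7''S,8''S) | COc1cc(C[C@H]2C(=O)OC[C@@H]2[C@@H](O)c2ccc(O[C@@H](CO)[C@@H](O)c3cc(OC)c(OCc4ccccc4)cc3Br)c(OC)c2)ccc1OCc1ccccc1 | intermediate
16 | CNP0233652.1 (3R,4R,7R,7''S,8''S) | COc1cc(C[C@H]2C(=O)OC[C@@H]2[C@@H](O)c2ccc(O[C@@H](CO)[C@@H](O)c3ccc(O)c(OC)c3)c(OC)c2)ccc1O | target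

## Step count and risk
Total step count: 7, with each one-pot sequence counted once.
Longest linear sequence: 5 (steps 1, 3, 4, 6, 7; 1 → 5 → 9 → 11 → 15 → 16).

**Step 6 (new reaction).** It could fail through self-aldol of 11, a poor syn/anti ratio, or retro-aldol or epimerisation of 14. The fallback uses known chemistry, an auxiliary-controlled Evans syn glycolate aldol, which sets out from 11 and comes back at 15. Pinnick oxidation of 11 (NaClO2, NaH2PO4, 2-methyl-2-butene, t-BuOH/H2O) gives the aryloxyacetic acid F1. PivCl/Et3N turns it into the mixed pivalic anhydride F2, which acylates (R)-4-benzyl-2-oxazolidinone (LiCl, THF) to give the N-(aryloxyacetyl)oxazolidinone F3. Bu2BOTf (2.3 equiv, one of which is taken up by C7–OH) and i-Pr2NEt in CH2Cl2 at −78 °C give the (Z)-boron enolate F4. This adds to 13 through a Zimmerman–Traxler chair and gives, after H2O2/pH 7 work-up, the syn-aldol imide F5 (2R,3S). NaBH4 in THF/H2O then removes the auxiliary reductively without touching the lactone and gives 15.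

**Step 1.** The 4-alkoxy-3-methoxy aldehyde 1 is a weak acceptor, so self-aldol of 2 may win. The fallback is a traceless-activator and protecting-group relay that sets out from 13 and 2 and comes back at 5. The same L-proline/NaBH4 sequence is run on the ortho-bromo aldehyde 13, a substrate class on which this cross-aldol is established. It passes through the bromo anti-aldol aldehyde F6 and the bromo diol ester F7 to the bromo benzyl-ether lactone F8. H2, Pd/C and NaOAc remove Br and Bn to give the phenol lactone F9. Allyl bromide/K2CO3 in acetone alkylates only the phenol and gives 5. This costs two extra steps.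

**Step 3.** It could fail through alkoxide-triggered translactonisation to the 5-aryl lactone, O-benzylation, or incomplete second deprotonation. The fallback gives up the dianion and masks the carbinol; it sets out from 5 and comes back at 9. TBSCl/imidazole in DMF gives the silyl ether F10. LiHMDS (1.1 equiv, THF, −78 °C) gives its lithium enolate F11. Bromide 7 alkylates this anti to the C4 substituent to give the trans silyl-ether lactone F12. TBAF buffered with AcOH returns 9. This costs two extra steps.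

## Further compounds
F1 | step 6 | 2-{4-[(R)-{(3R,4R)-4-[4-(benzyloxy)-3-methoxybenzyl]-5-oxotetrahydrofuran-3-yl}(hydroxy)methyl]-2-methoxyphenoxy}acetic acid | COc1cc(C[C@H]2C(=O)OC[C@@H]2[C@@H](O)c2ccc(OCC(=O)O)c(OC)c2)ccc1OCc1ccccc1
F2 | step 6 | mixed pivalic anhydride of F1 | COc1cc(C[C@H]2C(=O)OC[C@@H]2[C@@H](O)c2ccc(OCC(=O)OC(=O)C(C)(C)C)c(OC)c2)ccc1OCc1ccccc1
F3 | step 6 | (R)-4-benzyl-3-(aryloxyacetyl)oxazolidin-2-one from F1 | COc1cc(C[C@H]2C(=O)OC[C@@H]2[C@@H](O)c2ccc(OCC(=O)N3[C@H](Cc4ccccc4)COC3=O)c(OC)c2)ccc1OCc1ccccc1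
F4 | step 6 | (Z)-dibutylboron enolate of F3, C7–O-dibutylborinate | COc1cc(C[C@H]2C(=O)OC[C@@H]2[C@@H](OB(CCCC)CCCC)c2ccc(O/C=C(\OB(CCCC)CCCC)N3[C@H](Cc4ccccc4)COC3=O)c(OC)c2)ccc1OCc1ccccc1
F5 | step 6 | Evans syn-aldol imide, (2R,3S)-acyl chain on (R)-4-benzyloxazolidin-2-one | COc1cc(C[C@H]2C(=O)OC[C@@H]2[C@@H](O)c2ccc(O[C@@H](C(=O)N3[C@H](Cc4ccccc4)COC3=O)[C@@H](O)c3cc(OC)c(OCc4ccccc4)cc3Br)c(OC)c2)ccc1OCc1ccccc1
F6 | step 1 | methyl (3S,4R)-4-[4-(benzyloxy)-2-bromo-5-methoxyphenyl]-3-formyl-4-hydroxybutanoate | COC(=O)C[C@H](C=O)[C@@H](O)c1cc(OC)c(OCc2ccccc2)cc1Br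
F7 | step 1 | methyl (3R,4R)-4-[4-(benzyloxy)-2-bromo-5-methoxyphenyl]-4-hydroxy-3-(hydroxymethyl)butanoate | COC(=O)C[C@H](CO)[C@@H](O)c1cc(OC)c(OCc2ccccc2)cc1Br
F8 | step 1 | (4R)-4-{(R)-[4-(benzyloxy)-2-bromo-5-methoxyphenyl](hydroxy)methyl}dihydrofuran-2(3H)-one | O=C1C[C@H](CO1)[C@@H](O)c2cc(OC)c(OCc3ccccc3)cc2Br
F9 | step 1 | (4R)-4-[(R)-hydroxy(4-hydroxy-3-methoxyphenyl)methyl]dihydrofuran-2(3H)-one | O=C1C[C@H](CO1)[C@@H](O)c2ccc(O)c(OC)c2
F10 | step 3 | (4R)-4-{(R)-[4-(allyloxy)-3-methoxyphenyl][(tert-butyldimethylsilyl)oxy]methyl}dihydrofuran-2(3H)-one | O=C1C[C@H](CO1)[C@@H](O[Si](C)(C)C(C)(C)C)c2ccc(OCC=C)c(OC)c2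
F11 | step 3 | lithium enolate of F10 | [Li+].[O-]C1=C[C@H](CO1)[C@@H](O[Si](C)(C)C(C)(C)C)c2ccc(OCC=C)c(OC)c2
F12 | step 3 | C7–O-TBS ether of 9 (3R,4R,7R) | COc1cc(C[C@H]2C(=O)OC[C@@H]2[C@@H](O[Si](C)(C)C(C)(C)C)c2ccc(OCC=C)c(OC)c2)ccc1OCc1ccccc1
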